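The constants used here are invented; the rest is arithmetic.

I began with X, the catalyst.

    D + X ⇌ D.X (K1 = 0.82 M⁻¹, k1 = 63 M⁻¹ s⁻¹)
    D.X → X + Q (k2 = 2.4 s⁻¹)
    E ⇌ Q, rate k3*(cs3 - [Q]) while solid is left; crystals form when [Q] > cs3 (cs3 = 0.47 M, k3 = 0.42 s⁻¹)

D 2.0 M; X 1.5 mol%; time 80 s

- Q and E together at 80 s, in percent of the D charged
- the change that raises the amount of Q and E together at 80 s, in percent of the D charged most ("none" if none brings more than 2 percentage points) (midnight / noon / summer / none)
- amount of Q and E together at 80 s, in percent of the D charged, after midnight

- midnight: doubling the solubility in step 3, all else as stated
- noon: doubling the dissolution coefficient of step 3, all else as stated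
- summer: doubling the amount of X, all else as stated

- amounts and yields of Q count E too
- given per volume of solution although it is solid: E
- run time (flask): 80 s

The crystal step moves product between Q and E, which are counted together, so I set it aside, and my reckoning gave midnight and noon no gain.

I turned the question round: for summer to be useless, less than 2 percentage points of the D would have to remain at 80 s. How far was this flask from that? I solved both ends. With c(D) far above a concentration length L, the Michaelis constant, X works flat out and c(D) falls steadily; with c(D) far below L, it falls exponentially, by a factor e for each L of budget spent. Joined, the two ends say that X has a budget B, pays the charge of D from it, and spends the rest on the tail: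

L = (back constant of the first step + constant of the second) / (forward constant of the first) = 1.26 M

B = constant of the second step × charged c(X) × time = 2.4 s⁻¹ × 0.0300 M × 80 s = 5.76 M

n = (B − charged c(D)) / L = 2.99

share of D left = exp(−n) = 5.03%

I call n the spare budget. Useless summer needed n of 3.91, and this flask stood lower. So I committed to y of 95.0%, the same for midnight, and summer as best, gaining 5 points.

The forecast gave 95.1% (94.6% to 95.6%), summer as best and 95.1% after midnight, holding that “step 3 only divides product between dissolved Q and E”. My y lay close to that figure, though not on it, at 95.0%.

The simulation gave 95.1%, summer as best with 4.8 points, and 95.1% after midnight. At 80.0 s the flask held 4.79% of its D unbound. Doubling X and doubling the time each double B, which gives n of 7.57, and this flask at 160 s held 99.9% as Q and E.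

The neighbour with 0.80 M of D at the same loading has n of 1.20, lower than this flask's, so exp(−n) gives an estimate of 30.1% of its D left. The simulation left 25.7%, and y there came to 74.1%.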